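**Plan**

- Retrosynthesis (tetralone numbering: C1 ketone, C3 carbinol, C5 pyronyl, C6 phenyl, C8 phenol; ring B = C1–C4 with C4a/C8a): remove the three O-protecting groups; cut C4–C4a and reconnect C4 to C1, giving a cis-1-aryl-3-benzyloxycyclobutan-1-ol with a C4a triflate; cut the pyrone to a C5 aldehyde and a dioxinone; cut C8a–C1 to an ortho-lithiated phenoxide and 3-(benzyloxy)cyclobutanone.
- Enabling feature: C1–C2–C3–C4 with its oxygen on C3 is a latent 3-oxygenated cyclobutanone. C3 is prochiral and the two C1–CH2 bonds are enantiotopic, so breaking one and bonding the freed CH2 to C4a makes ring B and the stereocentre together.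
- Forward: ring A is bought as biphenyl-3,5-diol. Bromination between the oxygens and unmasking of one phenol are followed by C8a–C1 (cyclobutanol), C5 formylation ortho to the free phenol, triflation, the pyrone ring, ring B by ring expansion, and one deprotection.
- Stereochemistry: the cyclobutanol is achiral (hydroxyl cis to benzyloxy, both ring centres pseudo-asymmetric). C3 (S) is created by the chiral palladium catalyst in the ring expansion and is not touched afterwards.
- The cyclobutanol also masks the β-alkoxy ketone, which never meets an enolate-forming base. The C4a phenol is freed before the acid-labile carbinol exists, so no strongly acidic step is needed while the four-membered ring is present.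

Key step: step 11

Assumption: the sense of induction of the chiral ligand in step 11 cannot be predicted with certainty; the enantiomer of tBu-PHOX meant is the one that delivers the (S)-ketone.

**Step 1**
Reactants: 1 biphenyl-3,5-diol
Product: 2 3,5-dimethoxybiphenyl
Conditions: MeI, K2CO3, acetone, reflux
Reagents that add atoms: iodomethane, CI
Why: Williamson etherification of both phenols gives the dimethyl ether whose two oxygens jointly direct the next metalation.

**Step 2**
Reactants: 2 3,5-dimethoxybiphenyl
Product: 4 4-bromo-3,5-dimethoxybiphenyl, via (2,6-dimethoxy-4-phenylphenyl)lithium 3 (not isolated)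
Conditions: n-BuLi, THF, 0 °C → rt; then BrCCl2CCl2Br, −78 °C → rt
Reagents that add atoms: 1,2-dibromo-1,1,2,2-tetrachloroethane, BrC(Cl)(Cl)C(Cl)(Cl)Br
Why: Directed ortho-metalation should occur at the position flanked by both methoxy groups, and the aryllithium is brominated by halogen transfer from the polyhalide.

**Step 3**
Reactants: 4 4-bromo-3,5-dimethoxybiphenyl
Product: 5 4-bromo-5-methoxybiphenyl-3-ol
Conditions: BBr3 (1.05 equiv), CH2Cl2, −78 → 0 °C; then H2O
Reagents that add atoms: none
Why: BBr3 ether cleavage with one equivalent should stop after the first methyl group because the aryloxyborane formed is deactivated, and since 4 is symmetric either methoxy group gives the same phenol.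

**Step 4**
Reactants: 5 4-bromo-5-methoxybiphenyl-3-ol; 6 3-(benzyloxy)cyclobutan-1-one
Product: 8 4-[cis-3-(benzyloxy)-1-hydroxycyclobutyl]-5-methoxybiphenyl-3-ol (hydroxyl cis to benzyloxy), via lithium 2-lithio-3-methoxy-5-phenylphenolate 7 (not isolated)
Conditions: n-BuLi (2.2 equiv), THF, −78 → −20 °C; then 6, −78 → 0 °C; pH 7 buffer
Reagents that add atoms: none
Why: Phenol deprotonation and bromine–lithium exchange give an ortho-lithiated phenoxide whose 1,2-addition to the strained ketone should take place on the face opposite the benzyloxy group, placing hydroxyl and benzyloxy cis on an achiral ring and delivering the C4a phenol free without any deprotection.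

**Step 5**
Reactants: 8 4-[cis-3-(benzyloxy)-1-hydroxycyclobutyl]-5-methoxybiphenyl-3-ol
Product: 10 4-[cis-3-(benzyloxy)-1-hydroxycyclobutyl]-3-hydroxy-5-methoxybiphenyl-2-carbaldehyde, via hydroxymethyl phenol 9 (not isolated)
Conditions: MgCl2, Et3N, (CH2O)n, THF, 65 °C; aq NH4Cl
Reagents that add atoms: paraformaldehyde (as formaldehyde), C=O
Why: Magnesium-phenoxide-directed ortho-formylation (Casnati–Skattebøl reaction) can only reach the single free ortho position of the phenol, the future C5, and its non-acidic conditions should spare the tertiary benzylic alcohol.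

**Step 6**
Reactants: 10 4-[cis-3-(benzyloxy)-1-hydroxycyclobutyl]-3-hydroxy-5-methoxybiphenyl-2-carbaldehyde
Product: 11 4-[cis-3-(benzyloxy)-1-hydroxycyclobutyl]-2-formyl-5-methoxybiphenyl-3-yl trifluoromethanesulfonate
Conditions: PhNTf2, Cs2CO3, DMF, 0 °C → rt
Reagents that add atoms: N-phenylbis(trifluoromethanesulfonimide), O=S(=O)(N(c1ccccc1)S(=O)(=O)C(F)(F)F)C(F)(F)F
Why: Sulfonyl transfer from the mild triflimide to the cesium phenoxide should triflate the acidic salicylaldehyde-type phenol only, the hindered tertiary alcohol being inert, and it blocks chromone formation in the steps that follow.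

**Step 7**
Reactants: 11 4-[cis-3-(benzyloxy)-1-hydroxycyclobutyl]-2-formyl-5-methoxybiphenyl-3-yl trifluoromethanesulfonate; 12 2,2,6-trimethyl-4H-1,3-dioxin-4-one
Product: 14 4-[cis-3-(benzyloxy)-1-hydroxycyclobutyl]-2-[2-(2,2-dimethyl-4-oxo-4H-1,3-dioxin-6-yl)-1-hydroxyethyl]-5-methoxybiphenyl-3-yl trifluoromethanesulfonate (racemic at the new carbinol), via lithium dienolate 13 (not isolated)
Conditions: LiN(i-Pr)2 (3.2 equiv), 12 (3.2 equiv), THF, −78 °C; then 11, −78 °C; pH 7 buffer
Reagents that add atoms: none
Why: Vinylogous aldol addition of the lithium dienolate through its exocyclic γ-carbon is a standard route to δ-hydroxy dioxinones; the excess base only turns the tertiary alcohol into its alkoxide, and the new carbinol centre is removed in the next step.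

**Step 8**
Reactants: 14 4-[cis-3-(benzyloxy)-1-hydroxycyclobutyl]-2-[2-(2,2-dimethyl-4-oxo-4H-1,3-dioxin-6-yl)-1-hydroxyethyl]-5-methoxybiphenyl-3-yl trifluoromethanesulfonate
Product: 15 4-[cis-3-(benzyloxy)-1-hydroxycyclobutyl]-2-[(2,2-dimethyl-4-oxo-4H-1,3-dioxin-6-yl)acetyl]-5-methoxybiphenyl-3-yl trifluoromethanesulfonate
Conditions: Dess–Martin periodinane, pyridine, CH2Cl2, 0 °C → rt
Reagents that add atoms: none
Why: Dess–Martin oxidation should convert the secondary benzylic alcohol into the ketone under buffered conditions that leave the tertiary alcohol and the triflate untouched.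

**Step 9**
Reactants: 15 4-[cis-3-(benzyloxy)-1-hydroxycyclobutyl]-2-[(2,2-dimethyl-4-oxo-4H-1,3-dioxin-6-yl)acetyl]-5-methoxybiphenyl-3-yl trifluoromethanesulfonate
Product: 17 4-[cis-3-(benzyloxy)-1-hydroxycyclobutyl]-2-(4-hydroxy-2-oxo-2H-pyran-6-yl)-5-methoxybiphenyl-3-yl trifluoromethanesulfonate, via acylketene 16 (not isolated)
Conditions: toluene, 105 °C
Reagents that add atoms: none
Why: Thermal retro-hetero-Diels–Alder loss of acetone from the dioxinone gives an acylketene that the enol oxygen of the neighbouring aryl ketone should trap as the 4-hydroxy-2-pyrone, with no acid or base present.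

**Step 10**
Reactants: 17 4-[cis-3-(benzyloxy)-1-hydroxycyclobutyl]-2-(4-hydroxy-2-oxo-2H-pyran-6-yl)-5-methoxybiphenyl-3-yl trifluoromethanesulfonate
Product: 18 4-[cis-3-(benzyloxy)-1-hydroxycyclobutyl]-2-[4-(benzyloxy)-2-oxo-2H-pyran-6-yl]-5-methoxybiphenyl-3-yl trifluoromethanesulfonate
Conditions: BnOH, PPh3, DIAD, THF, 0 °C → rt
Reagents that add atoms: benzyl alcohol, OCc1ccccc1
Why: Mitsunobu alkylation of the acidic 4-hydroxy-2-pyrone (a vinylogous carboxylic acid) should take place on the 4-oxygen, and the tertiary alcohol cannot be activated under these conditions.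

**Step 11**
Reactants: 18 4-[cis-3-(benzyloxy)-1-hydroxycyclobutyl]-2-[4-(benzyloxy)-2-oxo-2H-pyran-6-yl]-5-methoxybiphenyl-3-yl trifluoromethanesulfonate
Product: 19 (S)-3-(benzyloxy)-5-[4-(benzyloxy)-2-oxo-2H-pyran-6-yl]-8-methoxy-6-phenyl-3,4-dihydronaphthalen-1(2H)-one
Conditions: Pd(OAc)2 (10 mol%), tBu-PHOX (15 mol%, the one enantiomer that delivers 19), Cs2CO3, toluene, 70 °C
Reagents that add atoms: none
Why: Proposed new method: zerovalent palladium formed from Pd(OAc)2 and the phosphine inserts into the C4a–O triflate bond, the cationic aryl complex of divalent palladium binds the neighbouring tertiary alkoxide, strain-driven β-carbon elimination cleaves one of the two enantiotopic C1–CH2 bonds to unveil the C1 ketone and a seven-membered alkyl(aryl)palladacycle, and C(sp3)–C(sp2) reductive elimination forms C4–C4a. The closest known reaction type is the palladium-catalysed enantioselective ring-opening arylation of prochiral tert-cyclobutanols with aryl halides or triflates under Pd(OAc)2, a chiral P,N ligand and Cs2CO3, made intramolecular here so that the arene is inserted into the cleaved bond. Ring B closes by reductive elimination from the seven-membered palladacycle, a net two-carbon expansion of the four-membered ring in which alkyl and aryl are held cis on the metal. The C3 stereocentre is set in the irreversible β-carbon elimination by the chiral ligand, which distinguishes the two enantiotopic ring bonds of the achiral cis-cyclobutanol. The step needs reductive elimination to outrun β-hydride and β-benzyloxide elimination at C3, which the enforced cis geometry of the palladacycle and the hemilabile nitrogen donor should favour, and it needs the triflate to survive the base, which its two substituted ortho positions and heterogeneous Cs2CO3 in toluene should secure.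

**Step 12**
Reactants: 19 (S)-3-(benzyloxy)-5-[4-(benzyloxy)-2-oxo-2H-pyran-6-yl]-8-methoxy-6-phenyl-3,4-dihydronaphthalen-1(2H)-one
Product: 20 wailupemycin F [(S)-3,8-dihydroxy-5-(4-hydroxy-2-oxo-2H-pyran-6-yl)-6-phenyl-3,4-dihydronaphthalen-1(2H)-one]
Conditions: BCl3, C6HMe5, CH2Cl2, −78 → −40 °C; then H2O
Reagents that add atoms: none
Why: BCl3 should cleave the C8 methyl ether through its six-membered chelate with the C1 carbonyl and both benzyl ethers by Lewis-acid debenzylation with pentamethylbenzene as a non-basic cation trap, the low temperature keeping the β-hydroxy ketone from eliminating and leaving C3 untouched.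

**Compound list**

1 | biphenyl-3,5-diol | Oc1cc(O)cc(-c2ccccc2)c1 | starting material
2 | 3,5-dimethoxybiphenyl | COc1cc(OC)cc(-c2ccccc2)c1 | intermediate
3 | (2,6-dimethoxy-4-phenylphenyl)lithium | [Li]c1c(OC)cc(-c2ccccc2)cc1OC | intermediate
4 | 4-bromo-3,5-dimethoxybiphenyl | COc1cc(-c2ccccc2)cc(OC)c1Br | intermediate
5 | 4-bromo-5-methoxybiphenyl-3-ol | COc1cc(-c2ccccc2)cc(O)c1Br | intermediate
6 | 3-(benzyloxy)cyclobutan-1-one | O=C1CC(OCc2ccccc2)C1 | starting material
7 | lithium 2-lithio-3-methoxy-5-phenylphenolate | [Li]Oc1cc(-c2ccccc2)cc(OC)c1[Li] | intermediate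
8 | 4-[cis-3-(benzyloxy)-1-hydroxycyclobutyl]-5-methoxybiphenyl-3-ol (hydroxyl cis to benzyloxy) | O[C@]1(c2c(OC)cc(-c3ccccc3)cc2O)C[C@H](OCc2ccccc2)C1 | intermediate
9 | 4-[cis-3-(benzyloxy)-1-hydroxycyclobutyl]-2-(hydroxymethyl)-5-methoxybiphenyl-3-ol | O[C@]1(c2c(OC)cc(-c3ccccc3)c(CO)c2O)C[C@H](OCc2ccccc2)C1 | intermediate
10 | 4-[cis-3-(benzyloxy)-1-hydroxycyclobutyl]-3-hydroxy-5-methoxybiphenyl-2-carbaldehyde | O[C@]1(c2c(OC)cc(-c3ccccc3)c(C=O)c2O)C[C@H](OCc2ccccc2)C1 | intermediate
11 | 4-[cis-3-(benzyloxy)-1-hydroxycyclobutyl]-2-formyl-5-methoxybiphenyl-3-yl trifluoromethanesulfonate | O[C@]1(c2c(OC)cc(-c3ccccc3)c(C=O)c2OS(=O)(=O)C(F)(F)F)C[C@H](OCc2ccccc2)C1 | intermediate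
12 | 2,2,6-trimethyl-4H-1,3-dioxin-4-one | CC1=CC(=O)OC(C)(C)O1 | starting material
13 | lithium 2,2-dimethyl-6-methylidene-6H-1,3-dioxin-4-olate | C=C1C=C(O[Li])OC(C)(C)O1 | intermediate
14 | 4-[cis-3-(benzyloxy)-1-hydroxycyclobutyl]-2-[2-(2,2-dimethyl-4-oxo-4H-1,3-dioxin-6-yl)-1-hydroxyethyl]-5-methoxybiphenyl-3-yl trifluoromethanesulfonate (racemic at the side-chain carbinol) | O[C@]1(c2c(OC)cc(-c3ccccc3)c(C(O)CC3=CC(=O)OC(C)(C)O3)c2OS(=O)(=O)C(F)(F)F)C[C@H](OCc2ccccc2)C1 | intermediate
15 | 4-[cis-3-(benzyloxy)-1-hydroxycyclobutyl]-2-[(2,2-dimethyl-4-oxo-4H-1,3-dioxin-6-yl)acetyl]-5-methoxybiphenyl-3-yl trifluoromethanesulfonate | O[C@]1(c2c(OC)cc(-c3ccccc3)c(C(=O)CC3=CC(=O)OC(C)(C)O3)c2OS(=O)(=O)C(F)(F)F)C[C@H](OCc2ccccc2)C1 | intermediate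
16 | 4-[cis-3-(benzyloxy)-1-hydroxycyclobutyl]-2-(3,5-dioxopent-4-enoyl)-5-methoxybiphenyl-3-yl trifluoromethanesulfonate (acylketene) | O[C@]1(c2c(OC)cc(-c3ccccc3)c(C(=O)CC(=O)C=C=O)c2OS(=O)(=O)C(F)(F)F)C[C@H](OCc2ccccc2)C1 | intermediate
17 | 4-[cis-3-(benzyloxy)-1-hydroxycyclobutyl]-2-(4-hydroxy-2-oxo-2H-pyran-6-yl)-5-methoxybiphenyl-3-yl trifluoromethanesulfonate | O[C@]1(c2c(OC)cc(-c3ccccc3)c(-c3cc(O)cc(=O)o3)c2OS(=O)(=O)C(F)(F)F)C[C@H](OCc2ccccc2)C1 | intermediate
18 | 4-[cis-3-(benzyloxy)-1-hydroxycyclobutyl]-2-[4-(benzyloxy)-2-oxo-2H-pyran-6-yl]-5-methoxybiphenyl-3-yl trifluoromethanesulfonate | O[C@]1(c2c(OC)cc(-c3ccccc3)c(-c3cc(OCc4ccccc4)cc(=O)o3)c2OS(=O)(=O)C(F)(F)F)C[C@H](OCc2ccccc2)C1 | intermediate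
19 | (S)-3-(benzyloxy)-5-[4-(benzyloxy)-2-oxo-2H-pyran-6-yl]-8-methoxy-6-phenyl-3,4-dihydronaphthalen-1(2H)-one | O=C1C[C@@H](OCc2ccccc2)Cc2c1c(OC)cc(-c1ccccc1)c2-c1cc(OCc3ccccc3)cc(=O)o1 | intermediate
20 | wailupemycin F, (S)-3,8-dihydroxy-5-(4-hydroxy-2-oxo-2H-pyran-6-yl)-6-phenyl-3,4-dihydronaphthalen-1(2H)-one | O=C1C[C@@H](O)Cc2c1c(O)cc(-c1ccccc1)c2-c1cc(O)cc(=O)o1 | target

**Step count and risks**

Total steps: 12. Longest linear sequence: 12 steps (1 → 20); compounds 6 and 12 enter as bought.

Steps most likely to fail: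

1. Step 11 (proposed new method).
   - What may go wrong: the five-membered arylpalladium alkoxide chelate may not reach the syn-periplanar geometry needed for β-carbon elimination, so protodetriflation or intermolecular ring-opening arylation takes over. After C–C cleavage, β-hydride or β-benzyloxide elimination may overtake reductive elimination. The ligand may discriminate the enantiotopic bonds poorly, or the triflyl group may be lost to base.
   - Fallback, known chemistry (radical ring opening, cross-electrophile coupling, resolution): setting out from 18, the cyclobutanol is opened by alkoxy-radical β-scission under hypoiodite conditions (PhI(OAc)2, I2, CH2Cl2, visible light). This should give racemic 2-[4-(benzyloxy)-2-oxo-2H-pyran-6-yl]-4-[3-(benzyloxy)-4-iodobutanoyl]-5-methoxybiphenyl-3-yl trifluoromethanesulfonate F1. Intramolecular nickel-catalysed reductive coupling of the primary iodide with the aryl triflate (NiBr2(dme), 4,4′-di-tert-butyl-2,2′-bipyridine, Zn dust, DMA) then forms C4–C4a and should give racemic 3-(benzyloxy)-5-[4-(benzyloxy)-2-oxo-2H-pyran-6-yl]-8-methoxy-6-phenyl-3,4-dihydronaphthalen-1(2H)-one F2. Preparative HPLC on a chiral stationary phase separates the S enantiomer, which is compound 19, where the route is rejoined.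

2. Step 5.
   - What may go wrong: electrophilic attack at the position flanked by phenyl and oxygen may be slow, and on heating the magnesium phenoxide the ortho-hydroxybenzylic tertiary carbinol may lose water through a quinone methide.
   - Fallback (formylation before the four-membered ring exists, with the aldehyde masked in the flask): setting out from 5, the same magnesium-mediated formylation (MgCl2, Et3N, (CH2O)n, THF, 65 °C) is run on the simple bromophenol, a standard substrate class, to give 4-bromo-3-hydroxy-5-methoxybiphenyl-2-carbaldehyde F3. LiN(Me)CH2CH2NMe2 (2 equiv, THF, −20 °C) deprotonates the phenol and adds to the aldehyde, masking it as the dilithium α-amino alkoxide F4. t-BuLi (−78 °C) exchanges the bromine to give the trilithiated aryllithium F5, which adds to ketone 6. Aqueous work-up releases the aldehyde and gives 10, where the route is rejoined.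

3. Step 12.
   - What may go wrong: forcing three ether cleavages at once with excess Lewis acid may bring about β-elimination of the C3 oxygen and aromatisation of ring B to a naphthol.
   - Fallback (staged deprotection ending under neutral conditions): setting out from 19, BCl3 (1.2 equiv, CH2Cl2, −78 °C) is used only for the chelation-controlled cleavage of the C8 methyl ether, to give (S)-3-(benzyloxy)-5-[4-(benzyloxy)-2-oxo-2H-pyran-6-yl]-8-hydroxy-6-phenyl-3,4-dihydronaphthalen-1(2H)-one F6. Hydrogenolysis (H2, Pd on carbon, EtOAc, rt) then removes both benzyl ethers and gives 20.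

**Further compounds**

F1 | step 11 | 2-[4-(benzyloxy)-2-oxo-2H-pyran-6-yl]-4-[3-(benzyloxy)-4-iodobutanoyl]-5-methoxybiphenyl-3-yl trifluoromethanesulfonate (racemic) | O=C(CC(OCc1ccccc1)CI)c1c(OC)cc(-c2ccccc2)c(-c2cc(OCc3ccccc3)cc(=O)o2)c1OS(=O)(=O)C(F)(F)F
F2 | step 11 | racemic 3-(benzyloxy)-5-[4-(benzyloxy)-2-oxo-2H-pyran-6-yl]-8-methoxy-6-phenyl-3,4-dihydronaphthalen-1(2H)-one | O=C1CC(OCc2ccccc2)Cc2c1c(OC)cc(-c1ccccc1)c2-c1cc(OCc3ccccc3)cc(=O)o1
F3 | step 5 | 4-bromo-3-hydroxy-5-methoxybiphenyl-2-carbaldehyde | O=Cc1c(-c2ccccc2)cc(OC)c(Br)c1O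
F4 | step 5 | dilithium α-amino alkoxide of F3 with N,N,N′-trimethylethylenediamine (phenoxide and hemiaminal alkoxide) | [Li]Oc1c(Br)c(OC)cc(-c2ccccc2)c1C(O[Li])N(C)CCN(C)C
F5 | step 5 | trilithiated species from F4 after bromine–lithium exchange | [Li]Oc1c([Li])c(OC)cc(-c2ccccc2)c1C(O[Li])N(C)CCN(C)C
F6 | step 12 | (S)-3-(benzyloxy)-5-[4-(benzyloxy)-2-oxo-2H-pyran-6-yl]-8-hydroxy-6-phenyl-3,4-dihydronaphthalen-1(2H)-one | O=C1C[C@@H](OCc2ccccc2)Cc2c1c(O)cc(-c1ccccc1)c2-c1cc(OCc3ccccc3)cc(=O)o1
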